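**Retrosynthetic overview**

- The target is ent-oritin-(4α→6)-epioritin-4α-ol. The interflavanyl bond C4(upper)–C6(lower) is cut as a Friedel–Crafts alkylation. Before inversion of its C3, the upper unit is the mirror image of the all-cis lower unit, so one achiral flavone (8) serves both halves.
- The pyranone ring C of 8 is made in one operation from aryl ketone 5 and acid chloride 6: enolate C-acylation forms C2–C3, and intramolecular SNAr by the diketonate oxygen forms O1–C8a.
- Enabling feature: C8a of ring A is ortho to C4a, so at the C4-ketone level a fluorine on C8a is a vinylogous acyl fluoride within reach of O1. C2, C3 and C4 of the lower ring C are all cis, so syn-hydrogenation of the flat pyranone can deliver them.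
- Ring order: ring A (bought) → ring C with ring B attached (key step) → dearomative hydrogenation to both antipodes → C4–C6 coupling → oxidation/reduction inversion at upper C3 → deprotection.

Key step: step 4

Remarks on the chemistry:
- Flavan numbering (O1, C2, C3, C4, C4a, C5–C8, C8a; rings A, B, C) is used throughout.
- SINpEt·HBF4 is 1,3-bis[1-(naphthalen-1-yl)ethyl]-4,5-dihydroimidazolium tetrafluoroborate.
- Assumption: the (R,R)-ligand is taken to give the (2R,3R,4R) series. If the sense of induction is the reverse, the two ligand antipodes are exchanged between steps 5 and 6.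

Step 1
Reactants: 1 3-fluorocatechol (3-fluorobenzene-1,2-diol)
Product: 2 1,2-bis(benzyloxy)-3-fluorobenzene
Conditions: BnBr (2.3 equiv), K2CO3 (3 equiv), DMF, 60 °C
Reagents that add atoms: benzyl bromide, BrCc1ccccc1
Why: Double Williamson etherification of the catechol gives benzyl ethers that should tolerate every later step and leave together at the end; no stereocentre is involved.

Step 2
Reactants: 2 1,2-bis(benzyloxy)-3-fluorobenzene; 3 (tert-butyldimethylsilyloxy)acetaldehyde
Product: 4 (±)-1-[3,4-bis(benzyloxy)-2-fluorophenyl]-2-[(tert-butyldimethylsilyl)oxy]ethan-1-ol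
Conditions: n-BuLi (1.05 equiv), THF, −78 °C; then 3, −78 °C; H2O quench
Reagents that add atoms: none
Why: Fluorine-directed ortho-lithiation removes the most acidic ring proton (ortho to F), and the aryllithium should add to the aldehyde at −78 °C before it can lose LiF; the carbinol centre forms racemic and is erased in step 3.

Step 3
Reactants: 4 (±)-1-[3,4-bis(benzyloxy)-2-fluorophenyl]-2-[(tert-butyldimethylsilyl)oxy]ethan-1-ol
Product: 5 1-[3,4-bis(benzyloxy)-2-fluorophenyl]-2-[(tert-butyldimethylsilyl)oxy]ethan-1-one
Conditions: IBX (1.5 equiv), DMSO/THF, 25 °C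
Reagents that add atoms: none
Why: IBX oxidation of a secondary benzylic alcohol to the aryl ketone runs under neutral conditions that should leave the silyl and benzyl ethers untouched; no stereocentre remains.

Step 4
Reactants: 5 1-[3,4-bis(benzyloxy)-2-fluorophenyl]-2-[(tert-butyldimethylsilyl)oxy]ethan-1-one; 6 4-(benzyloxy)benzoyl chloride
Product: 8 7,8-bis(benzyloxy)-2-[4-(benzyloxy)phenyl]-3-[(tert-butyldimethylsilyl)oxy]-4H-chromen-4-one, via lithium diketonate 7 (not isolated)
Conditions: LiN(SiMe3)2 (2.3 equiv), THF, −78 °C; 6, −78 to 0 °C; then 65 °C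
Reagents that add atoms: none
Why: LiN(SiMe3)2 forms the chelated lithium enolate of 5, which is C-acylated by 6 (Claisen-type acylation, new C2–C3 bond); the second equivalent of base converts the 2-silyloxy-1,3-diketone into diketonate 7, whose oxygen on C2 (the former acid chloride oxygen, O1) adds to C8a of ring A and expels fluoride (intramolecular SNAr, new O1–C8a bond). The closest known reaction type is the one-pot acylation/SNAr cyclisation of 2-halophenyl ketones with acid chlorides to chromones, flavones and 4-quinolones. Ring C closes by a 6-endo-trig addition–elimination at C8a through a Meisenheimer intermediate whose charge is taken up by the C4 carbonyl. No stereocentre is made: the step deliberately delivers a flat, achiral pyranone that already holds every skeletal atom of one flavan unit, so that C2, C3 and C4 can be set all-cis by hydrogenation and one compound can feed both halves of the dimer. The step needs C- over O-acylation (lithium chelate and excess base), closure through O1 and not the C4 oxygen (only O1 reaches C8a in a six-membered transition state), and a silyl ether that neither migrates to O1 nor is cleaved (bulky tert-butyldimethylsilyl group; fluoride leaves as insoluble LiF in THF).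

Step 5
Reactants: 8 7,8-bis(benzyloxy)-2-[4-(benzyloxy)phenyl]-3-[(tert-butyldimethylsilyl)oxy]-4H-chromen-4-one
Product: 10 (2R,3R,4R)-7,8-bis(benzyloxy)-2-[4-(benzyloxy)phenyl]chromane-3,4-diol, via silyl ether 9 (not isolated)
Conditions: Ru(cod)(2-methylallyl)2 (5 mol%), (R,R)-SINpEt·HBF4 (10 mol%), KOt-Bu (12 mol%), H2 (120 bar), toluene, 40 °C; then vented, Bu4NF, AcOH, THF, 0 °C
Reagents that add atoms: none
Why: Proposed new method: a chiral ruthenium–N-heterocyclic carbene hydride is expected to add H2 syn across the tetrasubstituted C2=C3 enol-ether bond of the pyranone from one enantioface (C2 and C3 cis, catalyst control) and then to reduce the C4 carbonyl of the resulting 2,3-cis chromanone from the face anti to the axial 3-silyloxy group (C4 cis, substrate control); the closest known reaction types are the ruthenium–carbene-catalysed asymmetric hydrogenation of flavones and chromones to cis-flavan-4-ols and the heterogeneous hydrogenation of flavonols to 2,3-cis-3,4-cis-flavan-3,4-diols, neither shown enantioselectively on a 3-oxygenated flavone; buffered fluoride then removes the silyl group.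

Step 6
Reactants: 8 7,8-bis(benzyloxy)-2-[4-(benzyloxy)phenyl]-3-[(tert-butyldimethylsilyl)oxy]-4H-chromen-4-one
Product: 12 (2S,3S,4S)-7,8-bis(benzyloxy)-2-[4-(benzyloxy)phenyl]chromane-3,4-diol, via silyl ether 11 (not isolated)
Conditions: Ru(cod)(2-methylallyl)2 (5 mol%), (S,S)-SINpEt·HBF4 (10 mol%), KOt-Bu (12 mol%), H2 (120 bar), toluene, 40 °C; then vented, Bu4NF, AcOH, THF, 0 °C
Reagents that add atoms: none
Why: Proposed new method: the same dearomative syn-hydrogenation of the pyranone C2=C3 bond followed by carbonyl reduction anti to the axial 3-silyloxy group, run with the antipodal ruthenium–carbene catalyst so that the opposite enantioface is hydrogenated and the all-cis (2S,3S,4S) series results; the closest known reaction type is again the ruthenium–carbene-catalysed asymmetric hydrogenation of flavones to cis-flavan-4-ols; buffered fluoride then removes the silyl group.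

Step 7
Reactants: 10 (2R,3R,4R)-7,8-bis(benzyloxy)-2-[4-(benzyloxy)phenyl]chromane-3,4-diol
Product: 13 cis-fused 3,4-cyclic carbonate of 10 (five-membered 1,3-dioxolan-2-one across C3–C4)
Conditions: 1,1'-carbonyldiimidazole (1.5 equiv), DMAP (cat.), THF, 50 °C
Reagents that add atoms: 1,1'-carbonyldiimidazole, O=C(n1ccnc1)n1ccnc1
Why: The carbonyldiimidazole acylates one hydroxyl and the cis neighbour closes the five-membered carbonate, which caps both hydroxyls and ties back the benzylic C4–O bond so that it cannot ionise productively in step 8; the stereocentres are untouched.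

Step 8
Reactants: 12 (2S,3S,4S)-7,8-bis(benzyloxy)-2-[4-(benzyloxy)phenyl]chromane-3,4-diol; 13 cis-fused 3,4-cyclic carbonate of 10 (3 equiv, excess recovered)
Product: 14 hexa-O-benzyl ent-epioritin-(4α→6)-epioritin-4α-ol 3,4-carbonate (lower unit: 13 substituted at C6; upper unit: (2S,3S)-2,3-cis-3,4-trans flavan-3-ol, 3-OH free)
Conditions: BF3·OEt2 (0.3 equiv), 4 Å MS, CH2Cl2, −40 to −20 °C, slow addition of 12
Reagents that add atoms: none
Why: Friedel–Crafts alkylation by an SN1 path: BF3 ionises the free benzylic 4-OH of 12 to a cation stabilised by the para 7-benzyloxy group (the water set free is held by the sieves), and C6 of 13 (ortho to O7 and para to O1, the most nucleophilic ring A position) should capture it on the face opposite the cis 2-aryl and 3-OH groups, so that upper C4 is set 3,4-trans and 2,4-trans by substrate control.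

Step 9
Reactants: 14 hexa-O-benzyl ent-epioritin-(4α→6)-epioritin-4α-ol 3,4-carbonate
Product: 15 upper flavan-3-one of 14 (upper 3-OH oxidised to C=O; upper C2 and C4 unchanged; lower carbonate intact)
Conditions: Dess–Martin periodinane (1.5 equiv), CH2Cl2, 0 to 25 °C
Reagents that add atoms: none
Why: Dess–Martin oxidation of the only free hydroxyl (the axial upper 3-OH) gives the flavan-3-one under non-basic conditions, so the enolisable C2 and C4 centres flanking the new ketone should not be disturbed.

Step 10
Reactants: 15 upper flavan-3-one of 14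
Product: 17 hexa-O-benzyl ent-oritin-(4α→6)-epioritin-4α-ol (upper unit 2,3-trans-3,4-cis; lower unit all-cis 3,4-diol), via inverted alcohol carbonate 16 (not isolated)
Conditions: LiAlH4 (4 equiv), THF, −78 °C; then 0 °C; aqueous potassium sodium tartrate work-up
Reagents that add atoms: none
Why: At −78 °C hydride should add axially to C3 from the face opposite the quasi-axial C4 aryl group, giving the equatorial 3-OH cis to the C4 aryl and trans to the equatorial C2 aryl (net inversion at upper C3 by oxidation–reduction, substrate control), and on warming the excess LiAlH4 reduces the cyclic carbonate to the free lower cis-diol and methanol (hydride reduction of a carbonate).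

Step 11
Reactants: 17 hexa-O-benzyl ent-oritin-(4α→6)-epioritin-4α-ol
Product: 18 ent-oritin-(4α→6)-epioritin-4α-ol; (2R,3R,4R)-2-(4-hydroxyphenyl)-6-[(2S,3R,4R)-3,7,8-trihydroxy-2-(4-hydroxyphenyl)chroman-4-yl]chromane-3,4,7,8-tetrol
Conditions: H2 (1 atm), Pd(OH)2/C, THF/MeOH, 25 °C, stopped at full debenzylation
Reagents that add atoms: none
Why: Hydrogenolysis of the six aryl benzyl ethers under neutral conditions, where O–benzyl cleavage is far faster than loss of the secondary benzylic 4-OH or of the ring C2–O bonds; no stereocentre is affected.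

**Compound list**

1 | 3-fluorocatechol | Oc1cccc(F)c1O | starting material
2 | 1,2-bis(benzyloxy)-3-fluorobenzene | Fc1cccc(OCc2ccccc2)c1OCc1ccccc1 | intermediate
3 | (tert-butyldimethylsilyloxy)acetaldehyde | O=CCO[Si](C)(C)C(C)(C)C | starting material
4 | (±)-1-[3,4-bis(benzyloxy)-2-fluorophenyl]-2-[(tert-butyldimethylsilyl)oxy]ethan-1-ol (racemic carbinol) | OC(CO[Si](C)(C)C(C)(C)C)c1ccc(OCc2ccccc2)c(OCc2ccccc2)c1F | intermediate
5 | 1-[3,4-bis(benzyloxy)-2-fluorophenyl]-2-[(tert-butyldimethylsilyl)oxy]ethan-1-one | O=C(CO[Si](C)(C)C(C)(C)C)c1ccc(OCc2ccccc2)c(OCc2ccccc2)c1F | intermediate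
6 | 4-(benzyloxy)benzoyl chloride | O=C(Cl)c1ccc(OCc2ccccc2)cc1 | starting material
7 | lithium enolate of 1-[3,4-bis(benzyloxy)-2-fluorophenyl]-3-[4-(benzyloxy)phenyl]-2-[(tert-butyldimethylsilyl)oxy]propane-1,3-dione | [Li+].[O-]C(c1ccc(OCc2ccccc2)cc1)=C(O[Si](C)(C)C(C)(C)C)C(=O)c1ccc(OCc2ccccc2)c(OCc2ccccc2)c1F | intermediate
8 | 7,8-bis(benzyloxy)-2-[4-(benzyloxy)phenyl]-3-[(tert-butyldimethylsilyl)oxy]-4H-chromen-4-one | O=c1c(O[Si](C)(C)C(C)(C)C)c(-c2ccc(OCc3ccccc3)cc2)oc2c(OCc3ccccc3)c(OCc3ccccc3)ccc12 | intermediate
9 | (2R,3R,4R)-7,8-bis(benzyloxy)-2-[4-(benzyloxy)phenyl]-3-[(tert-butyldimethylsilyl)oxy]chroman-4-ol (all-cis) | c1ccc(COc2ccc([C@H]3Oc4c(ccc(OCc5ccccc5)c4OCc4ccccc4)[C@@H](O)[C@H]3O[Si](C)(C)C(C)(C)C)cc2)cc1 | intermediate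
10 | (2R,3R,4R)-7,8-bis(benzyloxy)-2-[4-(benzyloxy)phenyl]chromane-3,4-diol (all-cis) | c1ccc(COc2ccc([C@H]3Oc4c(ccc(OCc5ccccc5)c4OCc4ccccc4)[C@@H](O)[C@H]3O)cc2)cc1 | intermediate
11 | (2S,3S,4S)-7,8-bis(benzyloxy)-2-[4-(benzyloxy)phenyl]-3-[(tert-butyldimethylsilyl)oxy]chroman-4-ol (all-cis) | c1ccc(COc2ccc([C@@H]3Oc4c(ccc(OCc5ccccc5)c4OCc4ccccc4)[C@H](O)[C@@H]3O[Si](C)(C)C(C)(C)C)cc2)cc1 | intermediate
12 | (2S,3S,4S)-7,8-bis(benzyloxy)-2-[4-(benzyloxy)phenyl]chromane-3,4-diol (all-cis) | c1ccc(COc2ccc([C@@H]3Oc4c(ccc(OCc5ccccc5)c4OCc4ccccc4)[C@H](O)[C@@H]3O)cc2)cc1 | intermediate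
13 | cis-fused 3,4-cyclic carbonate of 10 | c1ccc(COc2ccc([C@H]3Oc4c(ccc(OCc5ccccc5)c4OCc4ccccc4)[C@@H](O6)[C@H]3OC6=O)cc2)cc1 | intermediate
14 | hexa-O-benzyl ent-epioritin-(4α→6)-epioritin-4α-ol 3,4-carbonate (upper unit 2,3-cis-3,4-trans, 3-OH free) | c1ccc(COc2ccc([C@H]3Oc4c(cc([C@@H]5c6ccc(OCc7ccccc7)c(OCc7ccccc7)c6O[C@@H](c6ccc(OCc7ccccc7)cc6)[C@H]5O)c(OCc5ccccc5)c4OCc4ccccc4)[C@@H](O8)[C@H]3OC8=O)cc2)cc1 | intermediate
15 | upper flavan-3-one of 14 (2,4-trans-diaryl; lower carbonate intact) | c1ccc(COc2ccc([C@H]3Oc4c(cc([C@@H]5c6ccc(OCc7ccccc7)c(OCc7ccccc7)c6O[C@@H](c6ccc(OCc7ccccc7)cc6)C5=O)c(OCc5ccccc5)c4OCc4ccccc4)[C@@H](O8)[C@H]3OC8=O)cc2)cc1 | intermediate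
16 | hexa-O-benzyl ent-oritin-(4α→6)-epioritin-4α-ol 3,4-carbonate (upper unit 2,3-trans-3,4-cis) | c1ccc(COc2ccc([C@H]3Oc4c(cc([C@@H]5c6ccc(OCc7ccccc7)c(OCc7ccccc7)c6O[C@@H](c6ccc(OCc7ccccc7)cc6)[C@@H]5O)c(OCc5ccccc5)c4OCc4ccccc4)[C@@H](O8)[C@H]3OC8=O)cc2)cc1 | intermediate
17 | hexa-O-benzyl ent-oritin-(4α→6)-epioritin-4α-ol | c1ccc(COc2ccc([C@H]3Oc4c(cc([C@@H]5c6ccc(OCc7ccccc7)c(OCc7ccccc7)c6O[C@@H](c6ccc(OCc7ccccc7)cc6)[C@@H]5O)c(OCc5ccccc5)c4OCc4ccccc4)[C@@H](O)[C@H]3O)cc2)cc1 | intermediate
18 | ent-oritin-(4α→6)-epioritin-4α-ol | Oc1ccc([C@H]2Oc3c(cc([C@@H]4c5ccc(O)c(O)c5O[C@@H](c5ccc(O)cc5)[C@@H]4O)c(O)c3O)[C@@H](O)[C@H]2O)cc1 | target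

**Step count and risks**

Total step count: 11. Longest linear sequence: 10 steps (steps 1–5 and 7–11); step 6 branches from 8 and rejoins at step 8.

Steps most likely to fail:

1. Step 5. The hydrogenation may stall at the tetrasubstituted, electron-rich C2=C3 bond, or discriminate the enantiofaces poorly. The transient 2,3-cis chromanone may also epimerise at C3 under the basic conditions before its carbonyl is reduced, which would leak material into the 2,3-trans series. Fallback with known chemistry, setting out from 8: heterogeneous hydrogenation over W-2 Raney Ni (H2, 50 bar, EtOH/THF, 40 °C), the classical all-cis reduction of 3-oxygenated flavones under conditions mild enough to spare aryl benzyl ethers, should give the racemic all-cis silyl ether, that is, the 1:1 mixture of 9 and 11. Esterification of its 4-OH with (S)-O-methylmandelic acid (N,N'-dicyclohexylcarbodiimide, DMAP, CH2Cl2) and chromatographic separation of the two diastereomers should give the (S)-O-methylmandelate of the (2R,3R,4R) alcohol F1. Methanolysis (K2CO3, MeOH) returns 9, which is desilylated as in step 5, and the route is rejoined at 10.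

2. Step 6. The same processes may fail as in step 5: incomplete reduction, low facial selectivity, or C3 epimerisation of the intermediate chromanone. Fallback with known chemistry, setting out from 8 through the same racemic hydrogenation and esterification: the second diastereomer from the separation, the (S)-O-methylmandelate of the (2S,3S,4S) alcohol F2, is methanolysed (K2CO3, MeOH) to 11 and desilylated with Bu4NF/AcOH. The route is rejoined at 12, so one resolution supplies both antipodes and none of the racemate is discarded.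

3. Step 8. The cation from 12 may be captured by ring A of a second molecule of 12 (self-condensation) or by its hydroxyl groups (ether-linked oligomers) faster than by the only moderately nucleophilic pyrogallol-type ring A of 13. Prolonged Lewis acid exposure may also open the benzylic carbonate. Fallback, setting out from 12: acid-catalysed exchange with benzyl mercaptan (BnSH, cat. BF3·OEt2, CH2Cl2, −20 °C) traps the cation cleanly as the 3,4-trans 4-benzylsulfanyl flavan-3-ol F3. F3 is then added slowly to 13 and AgBF4 in CH2Cl2/THF at −40 °C. This thiophilic activation generates the same cation irreversibly, at low stationary concentration and without protic acid, and the route is rejoined at 14.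

Further compounds
F1 | step 5 | (S)-O-methylmandelate (4-O-ester) of 9 | c1ccc(COc2ccc([C@H]3Oc4c(ccc(OCc5ccccc5)c4OCc4ccccc4)[C@@H](OC(=O)[C@@H](OC)c4ccccc4)[C@H]3O[Si](C)(C)C(C)(C)C)cc2)cc1
F2 | step 6 | (S)-O-methylmandelate (4-O-ester) of 11 | c1ccc(COc2ccc([C@@H]3Oc4c(ccc(OCc5ccccc5)c4OCc4ccccc4)[C@H](OC(=O)[C@@H](OC)c4ccccc4)[C@@H]3O[Si](C)(C)C(C)(C)C)cc2)cc1
F3 | step 8 | (2S,3R,4R)-7,8-bis(benzyloxy)-2-[4-(benzyloxy)phenyl]-4-(benzylsulfanyl)chroman-3-ol (2,3-cis-3,4-trans) | c1ccc(COc2ccc([C@@H]3Oc4c(ccc(OCc5ccccc5)c4OCc4ccccc4)[C@@H](SCc4ccccc4)[C@@H]3O)cc2)cc1
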